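## The problem

The target 13 is 8-(4-hydroxybenzyl)diosmetin: a 5,7-dihydroxyflavone (ring A the benzo ring, ring C the 4-pyranone, ring B the 3-hydroxy-4-methoxyphenyl group on C2) whose C8 carries, through one CH2, a fourth ring D that is a para-substituted phenol (C1'' bears the CH2 link, C4'' the hydroxyl). It has no stereocentre, so nothing has to be controlled or relayed, and the only chiral intermediates are transient and racemic. The synthesis is decided by regiochemistry and chemoselectivity: C8 must be told apart from the similarly activated C6 of the phloroglucinol-type ring A, the single methyl ether on O4' must stay distinct from four free phenols, and the C8–CH2–C1'' diarylmethane has to be made at a position flanked by O1 and O7. The unprotected polyphenol is easily oxidised and C-alkylated, and the pyranone opens when hydroxide or hard nucleophiles attack C2. Any protecting group on O5 sits peri to the C4 carbonyl and is unusually acid-labile, and the C2=C3 bond must survive whatever reduction ends the route. The feature that opens the route is ring D itself: a phenol para to a CH2 substituent is the dehydrogenation product of a 4-substituted cyclohex-2-enone, and such an enone is the Michael–aldol annulation product of an aldehyde RCH2CHO with methyl vinyl ketone. Read this way, C1'' and C6'' are the α-carbon and carbonyl carbon of a propanal chain on C8, the CH2 link is its C3, and C2''–C5'' with the ring D oxygen come from methyl vinyl ketone. Diosmetin (1) already contains rings A, B and C with the correct O-methylation, so only the C8 chain and ring D have to be built.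

## Retrosynthesis

**13 ⇒ 12.** Three O–CH2Ph bonds are cut. Benzyl is chosen because it tolerates carbonate base, palladium coupling, amine/acid catalysis and aerobic palladium, and leaves by neutral hydrogenolysis without touching the O4' methyl ether, C2=C3 or the diarylmethane. Acetals or silyl ethers on O5 would not survive the acidic steps. The ring D hydroxyl of 12 needs no protection.

**12 ⇒ 10.** No skeletal bond is cut; ring D is taken back by one unsaturation to the racemic 4-substituted cyclohex-2-enone 10. The neighbouring option is to attach a preformed 4-oxygenated benzyl unit to C8. Friedel–Crafts benzylation of a free flavone would give C6/C8 mixtures and polybenzylation, and a cross-coupling variant needs a benzylmetal reagent. The enone is what makes ring D accessible from a four-carbon commodity. The forward step must stop at the phenol, pass through dienone 11 only transiently, and leave the benzyl ethers alone.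

**10 ⇒ 6 + 7.** C1''–C2'' and C5''=C6'' are cut, opening ring D to the C8 propanal 6 and methyl vinyl ketone (7). This is the largest simplification of the route: a six-membered ring is replaced by an unbranched aldehyde chain. The forward reaction must alkylate the aldehyde α-carbon once and close the 1,5-keto-aldehyde 8 through aldol 9 to the enone. No stereocontrol is required.

**6 ⇒ 4 + 5.** The C8–CH2 bond is cut. A Heck reaction of iodide 4 with allyl alcohol (5) installs all three chain carbons and the aldehyde oxidation level in one operation. The neighbouring cut is O7-allylation, Claisen rearrangement, hydroboration and oxidation. That sequence is several steps longer and puts the C8/C6 decision into a thermal rearrangement; it is kept as a fallback. The forward step must achieve oxidative addition into a di-ortho-substituted iodide and β-hydride elimination towards the carbinol carbon.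

**4 ⇒ 3.** The C8–I bond is cut. Iodination must favour C8 over C6 and over ring B. This is the known preference of 5,7-dialkoxyflavones, so O5 has to be alkylated before this step.

**3 ⇒ 1 + 2.** Three O–benzyl bonds are cut back to commercial diosmetin (1) and three equivalents of benzyl bromide (2), one for each phenol. Buying 1 removes the whole flavone assembly and the O4'/O3' differentiation from the problem.

## Roads not taken

Alternative 1: Ring C would be closed last by cutting O1–C8a and O1–C2. Ynone A2 would be treated with [RuCl2(p-cymene)]2 (divalent ruthenium) and PhI(O2CCF3)2 in CF3CO2H/(CF3CO)2O. The ring A ketone directs hydroxylation of its only free ortho C–H, and the new oxygen adds 6-endo to the alkyne to give tetrapivalate A1.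
- Merits: the C8 benzyl group is placed on a simple arene before the heterocycle exists, no single phenol has to be singled out as the ring oxygen, and the route is convergent and independent of a natural flavone.
- Weak points: the C–H bond to be oxidised is next to the benzyl-bearing carbon, and the ketone is buttressed by a pivalate on its other side, so metallacycle formation is hindered. The ynone sits in a strongly acidic anhydride medium with an electrophilic iodine oxidant, where alkyne hydration and oxidation of the diarylmethane are plausible. Ketone-directed hydroxylation is established for simple aryl ketones, not ynones. Four pivalates must later be removed with nucleophilic base from a base-sensitive pyranone.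
- Comparison: this road is more convergent and arguably more inventive. The chosen plan offers a key step that stays within known reaction types, and six steps from a purchasable flavone.

Alternative 2: Ring C would be cut at C4a–C4, C4–C3 and O1–C2. Iodophenol A4, carbon monoxide and alkyne A5 would combine under PdCl2(PPh3)2 (divalent palladium) and Et2NH to give tetrabenzyl flavone A3.
- Merits: three bonds and a ring form in one step, A3 is one hydrogenolysis from 13, and ring D arrives as an ordinary protected benzyl group, so no dehydrogenation is needed. In convergence and redox economy this road is better than the chosen one.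
- Weak points: A4 is a pentasubstituted, electron-rich iodide with both ortho positions occupied. Oxidative addition and CO insertion would be slow, inviting direct alkynylation without CO uptake and 5-exo instead of 6-endo closure. A4 itself requires a C-benzylation, differentiation of three ring oxygens and a regiodefined iodination, which imports the ring A regiochemistry problem in a longer form.
- Comparison: the chosen plan buys the ring A pattern and the O-methylation, and makes only one regiochemical decision (C8 iodination of 3), on a substrate class where the outcome is well mapped.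

Alternative 3: Ring A would be built last by cutting C7–C8 and C5–C6. Pyranone ester A7 would be deprotonated with LiN(SiMe3)2 at the side-chain CH2 and C-acetylated with N-acetylimidazole. The methyl ketone enolate would then close onto the ring ester, and enolisation would give A6.
- Merits: the C8 substituent is fixed by construction with no C6/C8 question, the 5,7-diol emerges free, and only two benzyl groups remain. In regiochemical certainty and protecting-group economy this road is superior.
- Weak points: the carbanion is secondary and hindered, so O-acylation and incomplete acylation compete. After acetylation the most acidic site is the new methine, not the methyl group that must attack the ester. The pyranone is exposed to a strong amide base. A7 is an unsymmetrical 2,6-disubstituted pyranone ester that needs its own multistep synthesis.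
- Comparison: the chosen plan never has to construct the pyranone or ring A and is shorter overall.

Key step: step 4

Remark: ring D carbons are numbered C1'' (bearing the CH2 link) to C6'', with oxygen on C4''. Intermediates 8, 9 and 10 are racemic, and none of their stereocentres survives into 13. Step 1 consumes three equivalents of benzyl bromide, one per phenol.

## Route

Step 1
Reactants: 1 diosmetin (5,7-dihydroxy-2-(3-hydroxy-4-methoxyphenyl)chromen-4-one); 2 benzyl bromide (three equivalents consumed, one per hydroxyl)
Product: 3 tri-O-benzyldiosmetin (5,7-bis(benzyloxy)-2-[3-(benzyloxy)-4-methoxyphenyl]chromen-4-one)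
Conditions: 2 (3.6 equiv), K2CO3 (5 equiv), Bu4NI (cat.), DMF, 70 °C
Reagents that add atoms: benzyl bromide (the second and third equivalents of 2), BrCc1ccccc1.BrCc1ccccc1
Why: Threefold Williamson etherification, each phenoxide taking one benzyl group from one equivalent of 2; O7 and O3' alkylate readily, and the hydrogen-bonded 5-OH follows with the excess of 2 and iodide catalysis in warm DMF. Capping O5 is what later steers electrophiles to C8, and all three groups leave together in step 6.

Step 2
Reactants: 3 tri-O-benzyldiosmetin
Product: 4 8-iodo-tri-O-benzyldiosmetin (5,7-bis(benzyloxy)-2-[3-(benzyloxy)-4-methoxyphenyl]-8-iodochromen-4-one)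
Conditions: NIS (1.1 equiv), CF3CO2H (cat.), MeCN/CH2Cl2, 0 °C to rt, dark
Reagents that add atoms: N-iodosuccinimide, O=C1CCC(=O)N1I
Why: Electrophilic aromatic iodination; ring A with three donor oxygens is far more nucleophilic than ring B or the benzyl rings. In 5,7-dialkoxyflavones attack goes to C8 (para to O5, next to the ring oxygen) and not to C6, which is crowded between two benzyloxy groups and is preferred only when a free chelated 5-OH is present.

Step 3
Reactants: 4 8-iodo-tri-O-benzyldiosmetin; 5 allyl alcohol (prop-2-en-1-ol)
Product: 6 C8 propanal (3-{5,7-bis(benzyloxy)-2-[3-(benzyloxy)-4-methoxyphenyl]-4-oxochromen-8-yl}propanal)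
Conditions: Pd(OAc)2 (divalent palladium, 5 mol%), Bu4NCl, NaHCO3, DMF, 50 °C
Reagents that add atoms: none
Why: Heck reaction of an aryl iodide with allyl alcohol under ligand-free phase-transfer conditions; the aryl group adds to the terminal alkene carbon, β-hydride elimination towards the carbinol carbon gives the enol, and tautomerisation releases the saturated 3-arylpropanal. 8-Iodoflavones are known to undergo Heck coupling despite two ortho substituents, and the trisubstituted, electron-poor C2=C3 bond does not compete.

Step 4
Reactants: 6 C8 propanal; 7 methyl vinyl ketone (but-3-en-2-one)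
Product: 10 racemic cyclohexenone (5,7-bis(benzyloxy)-2-[3-(benzyloxy)-4-methoxyphenyl]-8-[(4-oxocyclohex-2-en-1-yl)methyl]chromen-4-one), via keto-aldehyde Michael adduct 8 (not isolated), via β-hydroxy ketone 9 (not isolated)
Conditions: 7 (2 equiv), pyrrolidine (20 mol%), AcOH (20 mol%), THF, 0 °C to rt; then AcOH (1 equiv), 60 °C
Reagents that add atoms: none
Why: Pyrrolidine condenses with the unhindered aldehyde of 6 to an enamine whose nucleophilic carbon is the aldehyde α-carbon (the future C1'', already carrying the CH2 link to C8); conjugate addition to 7 and hydrolysis form C1''–C2'' and release keto-aldehyde 8. The methyl group of the new ketone then attacks the aldehyde carbon through its enamine or enol (C5''–C6'') to give aldol 9, and buffered acid at 60 °C dehydrates 9 to the conjugated enone 10 with the carbonyl para to C1''. The closest known reaction type is the amine-catalysed Michael–aldol (Robinson-type) annulation of α-unbranched aldehydes with methyl vinyl ketone, the standard entry to 4-substituted cyclohex-2-enones. Ring D closes in a 6-(enolendo)-exo-trig aldol mode, the only closure open to 8, since every other enolisable position would have to form a four-membered ring. The single new stereocentre C1'' is set in the Michael step under an achiral catalyst, so 10 is racemic by design, and the centre becomes sp2 in step 5. The step needs monoalkylation and cross- rather than self-condensation: the α-branched adduct 8 forms an enamine much more slowly than 6, the 1,5-dicarbonyl spacing makes the intramolecular aldol faster than any intermolecular one, and the excess of 7 intercepts the enamine of 6 before it can meet a second molecule of aldehyde. The benzyl ethers keep O7 from closing a lactol onto the aldehyde and keep phenoxides from adding to 7, and the 2-aryl-4-pyranone is a poor acceptor for a secondary amine present only in catalytic amount as its acetate.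

Step 5
Reactants: 10 racemic cyclohexenone
Product: 12 tri-O-benzyl ether of the target (5,7-bis(benzyloxy)-2-[3-(benzyloxy)-4-methoxyphenyl]-8-(4-hydroxybenzyl)chromen-4-one), via cyclohexa-2,5-dienone 11 (not isolated)
Conditions: Pd(O2CCF3)2 (divalent palladium, 5 mol%), 2-(dimethylamino)pyridine (10 mol%), TsOH (20 mol%), O2 (1 atm), DMSO, 80 °C
Reagents that add atoms: none
Why: Aerobic palladium-catalysed dehydrogenation of a cyclohexenone to a phenol; a palladium enolate at C3'' undergoes β-hydride elimination from C2'' to give dienone 11, which tautomerises through its C1''–H to the phenol and erases the racemic centre, while O2 regenerates the catalyst. Aryl benzyl ethers, the flavone and the diarylmethane CH2 are not oxidised under these conditions, and any partial loss of the acid-labile 5-O-benzyl group is harmless because step 6 removes it.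

Step 6
Reactants: 12 tri-O-benzyl ether of the target
Product: 13 target (5,7-dihydroxy-2-(3-hydroxy-4-methoxyphenyl)-8-(4-hydroxybenzyl)chromen-4-one)
Conditions: H2 (1 atm), 10% Pd/C, THF/MeOH, rt
Reagents that add atoms: none
Why: Catalytic hydrogenolysis of three aryl benzyl ethers; the vinylogous-ester C2=C3 bond, the diarylmethane C–C bonds and the O4' methyl ether are inert at 1 atm and room temperature.

## Compound list

1 | diosmetin, 5,7-dihydroxy-2-(3-hydroxy-4-methoxyphenyl)chromen-4-one | COc1ccc(-c2cc(=O)c3c(O)cc(O)cc3o2)cc1O | starting material
2 | benzyl bromide | BrCc1ccccc1 | starting material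
3 | 5,7-bis(benzyloxy)-2-[3-(benzyloxy)-4-methoxyphenyl]chromen-4-one | COc1ccc(-c2cc(=O)c3c(OCc4ccccc4)cc(OCc4ccccc4)cc3o2)cc1OCc1ccccc1 | intermediate
4 | 5,7-bis(benzyloxy)-2-[3-(benzyloxy)-4-methoxyphenyl]-8-iodochromen-4-one | COc1ccc(-c2cc(=O)c3c(OCc4ccccc4)cc(OCc4ccccc4)c(I)c3o2)cc1OCc1ccccc1 | intermediate
5 | allyl alcohol, prop-2-en-1-ol | OCC=C | starting material
6 | 3-{5,7-bis(benzyloxy)-2-[3-(benzyloxy)-4-methoxyphenyl]-4-oxochromen-8-yl}propanal | COc1ccc(-c2cc(=O)c3c(OCc4ccccc4)cc(OCc4ccccc4)c(CCC=O)c3o2)cc1OCc1ccccc1 | intermediate
7 | methyl vinyl ketone, but-3-en-2-one | CC(=O)C=C | starting material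
8 | racemic 2-({5,7-bis(benzyloxy)-2-[3-(benzyloxy)-4-methoxyphenyl]-4-oxochromen-8-yl}methyl)-5-oxohexanal, not isolated | COc1ccc(-c2cc(=O)c3c(OCc4ccccc4)cc(OCc4ccccc4)c(CC(C=O)CCC(C)=O)c3o2)cc1OCc1ccccc1 | intermediate
9 | 5,7-bis(benzyloxy)-2-[3-(benzyloxy)-4-methoxyphenyl]-8-[(2-hydroxy-4-oxocyclohexyl)methyl]chromen-4-one, racemic mixture of diastereomers, not isolated | COc1ccc(-c2cc(=O)c3c(OCc4ccccc4)cc(OCc4ccccc4)c(CC4CCC(=O)CC4O)c3o2)cc1OCc1ccccc1 | intermediate
10 | racemic 5,7-bis(benzyloxy)-2-[3-(benzyloxy)-4-methoxyphenyl]-8-[(4-oxocyclohex-2-en-1-yl)methyl]chromen-4-one | COc1ccc(-c2cc(=O)c3c(OCc4ccccc4)cc(OCc4ccccc4)c(CC4CCC(=O)C=C4)c3o2)cc1OCc1ccccc1 | intermediate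
11 | 5,7-bis(benzyloxy)-2-[3-(benzyloxy)-4-methoxyphenyl]-8-[(4-oxocyclohexa-2,5-dien-1-yl)methyl]chromen-4-one, not isolated | COc1ccc(-c2cc(=O)c3c(OCc4ccccc4)cc(OCc4ccccc4)c(CC4C=CC(=O)C=C4)c3o2)cc1OCc1ccccc1 | intermediate
12 | 5,7-bis(benzyloxy)-2-[3-(benzyloxy)-4-methoxyphenyl]-8-(4-hydroxybenzyl)chromen-4-one | COc1ccc(-c2cc(=O)c3c(OCc4ccccc4)cc(OCc4ccccc4)c(Cc4ccc(O)cc4)c3o2)cc1OCc1ccccc1 | intermediate
13 | 5,7-dihydroxy-2-(3-hydroxy-4-methoxyphenyl)-8-(4-hydroxybenzyl)chromen-4-one (no stereocentre) | COc1ccc(-c2cc(=O)c3c(O)cc(O)c(Cc4ccc(O)cc4)c3o2)cc1O | target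

## Step count and risk

Total step count: 6. Longest linear sequence: 6 steps, from diosmetin (1) to 13.

**Step 4 (key step).** The likely failures are self-condensation of the aldehyde, oligomerisation of the vinyl ketone, a second conjugate addition, or stalling at the open-chain stage before aldol closure. The fallback sets out from 6 and returns at 10, with the donor and acceptor roles reversed. α-Methylenation of 6 with aqueous formaldehyde under pyrrolidine/propionic acid catalysis would give the 2-methylene aldehyde F1. Base-catalysed Michael addition of allyl acetoacetate to F1, followed by aldol condensation of its methyl ketone onto the aldehyde, would give the allyl β-keto ester F2. Pd(PPh3)4 (zerovalent palladium) with morpholine would then remove the allyl group, and the β-keto acid would lose CO2 to give 10. Ring D is still grown on the same aldehyde and closed by the same C5''–C6'' aldol bond, but a stabilised 1,3-dicarbonyl donor replaces the aldehyde enamine.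

**Step 2.** The risk is attack at C6 or on ring B, or double iodination, since C6 and C8 are both activated. The fallback sets out from 1 and returns at 6, placing the C8 carbon by a sigmatropic shift from O7 instead. Allyl bromide with one equivalent of K2CO3 in DMF would alkylate the most acidic 7-OH to give 7-O-allyldiosmetin F3. Claisen rearrangement in N,N-diethylaniline near 200 °C would give 8-allyldiosmetin F4. Benzylation as in step 1 would give the 8-allyl tribenzyl ether F5, hydroboration with 9-BBN and oxidation with NaBO3 would give the primary alcohol F6, and Dess–Martin oxidation would give 6.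

**Step 3.** The risks are slow oxidative addition at the di-ortho-substituted iodide with competing reductive deiodination, and arylation at the internal alkene carbon giving a branched chain. The fallback sets out from 4 and returns at 6. Negishi coupling of 4 with commercial [2-(1,3-dioxolan-2-yl)ethyl]zinc bromide, using Pd(OAc)2 (divalent palladium) and the phosphine SPhos, would give the dioxolane acetal F7. Hydrolysis with dilute aqueous HCl in THF would release 6. The chain then arrives with a fixed linear connectivity and a masked aldehyde.

**Step 5.** The risks are incomplete dehydrogenation, catalyst inhibition by the many Lewis-basic oxygens, and acid-induced loss of the 5-O-benzyl group leading to a chelating 5-hydroxy ketone. The fallback sets out from 10 and returns at 12, using hydride abstraction instead of palladium catalysis. Soft enolisation with TBSOTf and Et3N would give the silyl dienol ether F8, DDQ would aromatise it to the aryl silyl ether F9, and Bu4NF would free the phenol 12.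

## Further compounds

F1 | step 4 | 2-({5,7-bis(benzyloxy)-2-[3-(benzyloxy)-4-methoxyphenyl]-4-oxochromen-8-yl}methyl)prop-2-enal | COc1ccc(-c2cc(=O)c3c(OCc4ccccc4)cc(OCc4ccccc4)c(CC(=C)C=O)c3o2)cc1OCc1ccccc1
F2 | step 4 | allyl 5-({5,7-bis(benzyloxy)-2-[3-(benzyloxy)-4-methoxyphenyl]-4-oxochromen-8-yl}methyl)-2-oxocyclohex-3-ene-1-carboxylate, racemic mixture of diastereomers | COc1ccc(-c2cc(=O)c3c(OCc4ccccc4)cc(OCc4ccccc4)c(CC4CC(C(=O)OCC=C)C(=O)C=C4)c3o2)cc1OCc1ccccc1
F3 | step 2 | 7-(allyloxy)-5-hydroxy-2-(3-hydroxy-4-methoxyphenyl)chromen-4-one | COc1ccc(-c2cc(=O)c3c(O)cc(OCC=C)cc3o2)cc1O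
F4 | step 2 | 8-allyl-5,7-dihydroxy-2-(3-hydroxy-4-methoxyphenyl)chromen-4-one | COc1ccc(-c2cc(=O)c3c(O)cc(O)c(CC=C)c3o2)cc1O
F5 | step 2 | 8-allyl-5,7-bis(benzyloxy)-2-[3-(benzyloxy)-4-methoxyphenyl]chromen-4-one | COc1ccc(-c2cc(=O)c3c(OCc4ccccc4)cc(OCc4ccccc4)c(CC=C)c3o2)cc1OCc1ccccc1
F6 | step 2 | 5,7-bis(benzyloxy)-2-[3-(benzyloxy)-4-methoxyphenyl]-8-(3-hydroxypropyl)chromen-4-one | COc1ccc(-c2cc(=O)c3c(OCc4ccccc4)cc(OCc4ccccc4)c(CCCO)c3o2)cc1OCc1ccccc1
F7 | step 3 | 5,7-bis(benzyloxy)-2-[3-(benzyloxy)-4-methoxyphenyl]-8-[2-(1,3-dioxolan-2-yl)ethyl]chromen-4-one | COc1ccc(-c2cc(=O)c3c(OCc4ccccc4)cc(OCc4ccccc4)c(CCC4OCCO4)c3o2)cc1OCc1ccccc1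
F8 | step 5 | racemic 5,7-bis(benzyloxy)-2-[3-(benzyloxy)-4-methoxyphenyl]-8-{[4-(tert-butyldimethylsilyloxy)cyclohexa-2,4-dien-1-yl]methyl}chromen-4-one | COc1ccc(-c2cc(=O)c3c(OCc4ccccc4)cc(OCc4ccccc4)c(CC4CC=C(O[Si](C)(C)C(C)(C)C)C=C4)c3o2)cc1OCc1ccccc1
F9 | step 5 | 5,7-bis(benzyloxy)-2-[3-(benzyloxy)-4-methoxyphenyl]-8-[4-(tert-butyldimethylsilyloxy)benzyl]chromen-4-one | COc1ccc(-c2cc(=O)c3c(OCc4ccccc4)cc(OCc4ccccc4)c(Cc4ccc(O[Si](C)(C)C(C)(C)C)cc4)c3o2)cc1OCc1ccccc1
A1 | alternative 1 | 8-benzylflavone tetrapivalate, 2-[4-methoxy-3-(pivaloyloxy)phenyl]-5,7-bis(pivaloyloxy)-8-[4-(pivaloyloxy)benzyl]chromen-4-one | COc1ccc(-c2cc(=O)c3c(OC(=O)C(C)(C)C)cc(OC(=O)C(C)(C)C)c(Cc4ccc(OC(=O)C(C)(C)C)cc4)c3o2)cc1OC(=O)C(C)(C)C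
A2 | alternative 1 | 1-{2,4-bis(pivaloyloxy)-5-[4-(pivaloyloxy)benzyl]phenyl}-3-[4-methoxy-3-(pivaloyloxy)phenyl]prop-2-yn-1-one | COc1ccc(C#CC(=O)c2cc(Cc3ccc(OC(=O)C(C)(C)C)cc3)c(OC(=O)C(C)(C)C)cc2OC(=O)C(C)(C)C)cc1OC(=O)C(C)(C)C
A3 | alternative 2 | 5,7-bis(benzyloxy)-8-[4-(benzyloxy)benzyl]-2-[3-(benzyloxy)-4-methoxyphenyl]chromen-4-one | COc1ccc(-c2cc(=O)c3c(OCc4ccccc4)cc(OCc4ccccc4)c(Cc4ccc(OCc5ccccc5)cc4)c3o2)cc1OCc1ccccc1
A4 | alternative 2 | 3,5-bis(benzyloxy)-2-[4-(benzyloxy)benzyl]-6-iodophenol | Oc1c(I)c(OCc2ccccc2)cc(OCc2ccccc2)c1Cc1ccc(OCc2ccccc2)cc1
A5 | alternative 2 | 2-(benzyloxy)-4-ethynyl-1-methoxybenzene | COc1ccc(C#C)cc1OCc1ccccc1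
A6 | alternative 3 | 8-[4-(benzyloxy)benzyl]-2-[3-(benzyloxy)-4-methoxyphenyl]-5,7-dihydroxychromen-4-one | COc1ccc(-c2cc(=O)c3c(O)cc(O)c(Cc4ccc(OCc5ccccc5)cc4)c3o2)cc1OCc1ccccc1
A7 | alternative 3 | methyl 6-[3-(benzyloxy)-4-methoxyphenyl]-2-{2-[4-(benzyloxy)phenyl]ethyl}-4-oxo-4H-pyran-3-carboxylate | COC(=O)c1c(CCc2ccc(OCc3ccccc3)cc2)oc(-c2ccc(OC)c(OCc3ccccc3)c2)cc1=O
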